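**Plan**

- Retrosynthesis: cut the two angelate C–O bonds and the silyl ethers; take C4–OH and C8–OH back to a C4 dienone (C8–O through a 7,8-epoxide) and C1–OH back to the ketone.
- Then contract the seven-membered ring to a benzene ring by excising C8a (bonds C8a–C3a and C8a–C8), which gives an α-methyl-α-diazoketone of a 2-alkyl-5-methylanisole; cut this at the aryl–C3 bond to an arylcuprate and an alkynoate.
- Enabling feature: ring atoms C3a, C4(O), C5, C6(Me), C7 and C8 are the six carbons of an anisole with O on C4 and Me on C6, and the quaternary C8a, flanked by the oxygenated C1, is a one-carbon acyl-carbene insert between C3a and C8.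
- Forward: aryl + alkynoate → enoate → tertiary carbinol → diazoketone → one event closes the five-membered ring and expands the benzene ring to the seven-membered ring → enol ether hydrolysis, C1 reduction, 7,8-epoxidation/reductive opening, C4 reduction, two successive angeloylations (C4–OH, then C8–OH), desilylation.
- Stereochemistry: C3 by catalysis (asymmetric epoxidation); C8a relayed from C3 in the ring expansion; C3a, C1 and C8 relayed from the angular methyl (protonation, hydride and epoxidation anti to it); C4 under thermodynamic control.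

Key step: step 7

Remark on the chemistry: ethyl 4-methylpent-2-ynoate (2) is taken as a purchasable building block; it is otherwise one step from 3-methylbut-1-yne and ethyl chloroformate.
Convention: bicyclic compounds carry azulene numbering (C1–C3, C3a, C4–C8, C8a); α is the face of the 8a-methyl group, β the opposite face.

**Route**

Step 1
Reactants: 1 1-bromo-2-methoxy-4-methylbenzene; 2 ethyl 4-methylpent-2-ynoate
Product: 6 ethyl (E)-3-(2-methoxy-4-methylphenyl)-4-methylpent-2-enoate, via aryllithium 3 (not isolated), via lithium diarylcuprate 4 (not isolated), via alkenylcuprate adduct 5 (not isolated)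
Conditions: 1 (2.2 equiv), n-BuLi, THF, −78 °C; CuBr·SMe2 (1.1 equiv), −40 °C; 2, −78 °C; MeOH then aq NH4Cl at −78 °C
Reagents that add atoms: none
Why: Syn-carbocupration of the alkynoate by the lithium diarylcuprate and protonation of the alkenylcopper at low temperature place aryl and H cis, which fixes the E-enoate (aryl trans to the ester); no stereocentre is formed.

Step 2
Reactants: 6 ethyl (E)-3-(2-methoxy-4-methylphenyl)-4-methylpent-2-enoate
Product: 7 ethyl (2S,3R)-3-(2-methoxy-4-methylphenyl)-3-(propan-2-yl)oxirane-2-carboxylate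
Conditions: D-fructose-derived 4,5-di-O-acetyl Shi ketone (0.3 equiv), Oxone (2KHSO5·KHSO4·K2SO4), NaHCO3, n-Bu4NHSO4, MeCN/aq Na2EDTA, 0 °C
Reagents that add atoms: potassium peroxymonosulfate (active component of Oxone), [K+].[O-]S(=O)(=O)OO
Why: Shi asymmetric epoxidation (chiral dioxirane, spiro transition state) of the trans-β-aryl enoate should deliver oxygen stereospecifically to the face that makes C3 R and C2 S, so the catalyst sets the one stereocentre from which all others are relayed.

Step 3
Reactants: 7 ethyl (2S,3R)-3-(2-methoxy-4-methylphenyl)-3-(propan-2-yl)oxirane-2-carboxylate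
Product: 8 ethyl (3R)-3-hydroxy-3-(2-methoxy-4-methylphenyl)-4-methylpentanoate
Conditions: SmI2 (2.5 equiv), Me2NCH2CH2OH, HMPA, THF, 0 °C
Reagents that add atoms: none
Why: Reductive opening of an α,β-epoxy ester by divalent samarium cleaves only the Cα–O bond, so the C3–O bond and the C3 configuration set in step 2 are kept.

Step 4
Reactants: 8 ethyl (3R)-3-hydroxy-3-(2-methoxy-4-methylphenyl)-4-methylpentanoate
Product: 9 ethyl (3R)-3-(2-methoxy-4-methylphenyl)-4-methyl-3-[(triethylsilyl)oxy]pentanoate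
Conditions: TESOTf, 2,6-lutidine, CH2Cl2, 0 °C → rt
Reagents that add atoms: triethylsilyl trifluoromethanesulfonate, CC[Si](CC)(CC)OS(=O)(=O)C(F)(F)F
Why: Silyl triflate silylation of the hindered tertiary alcohol; the silyl ether prevents O–H insertion of the later carbenoid and retro-aldol cleavage, and is removed in step 15.

Step 5
Reactants: 9 ethyl (3R)-3-(2-methoxy-4-methylphenyl)-4-methyl-3-[(triethylsilyl)oxy]pentanoate
Product: 11 (5R)-5-(2-methoxy-4-methylphenyl)-6-methyl-5-[(triethylsilyl)oxy]heptan-3-one, via Weinreb amide 10 (not isolated)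
Conditions: MeNH(OMe)·HCl, i-PrMgCl, THF, −20 °C; then EtMgBr, 0 °C → rt; aq NH4Cl
Reagents that add atoms: ethylmagnesium bromide, CC[Mg]Br; N,O-dimethylhydroxylamine hydrochloride, CNOC.Cl (to intermediate 10 only)
Why: One-pot Weinreb amidation of the ester and Grignard addition, whose chelated tetrahedral intermediate stops the reaction at the ethyl ketone; C3 of the chain is not involved.

Step 6
Reactants: 11 (5R)-5-(2-methoxy-4-methylphenyl)-6-methyl-5-[(triethylsilyl)oxy]heptan-3-one
Product: 13 (5R)-2-diazo-5-(2-methoxy-4-methylphenyl)-6-methyl-5-[(triethylsilyl)oxy]heptan-3-one, via trifluoroacetyl ketone 12 (not isolated)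
Conditions: LiN(SiMe3)2, THF, −78 °C; CF3CO2CH2CF3; aq NH4Cl wash, crude 12 carried on; then 4-AcNHC6H4SO2N3, Et3N, H2O, MeCN, rt
Reagents that add atoms: 4-acetamidobenzenesulfonyl azide, CC(=O)Nc1ccc(cc1)S(=O)(=O)N=[N+]=[N-]; 2,2,2-trifluoroethyl trifluoroacetate, FC(F)(F)COC(=O)C(F)(F)F (to intermediate 12 only)
Why: Regitz-type detrifluoroacetylative diazo transfer: kinetic enolisation at the unhindered ethyl CH2 (the other α-CH2 is neopentyl), C-trifluoroacetylation and azide transfer with loss of the trifluoroacetyl group give the α-methyl-α-diazoketone.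

Step 7
Reactants: 13 (5R)-2-diazo-5-(2-methoxy-4-methylphenyl)-6-methyl-5-[(triethylsilyl)oxy]heptan-3-one
Product: 15 (3R,8aR)-4-methoxy-6,8a-dimethyl-3-(propan-2-yl)-3-[(triethylsilyl)oxy]-3,8a-dihydroazulen-1(2H)-one, via norcaradiene 14 (not isolated)
Conditions: Rh2(OAc)4 (1 mol%), CH2Cl2, reflux, slow addition of 13
Reagents that add atoms: none
Why: Loss of N2 from 13 gives an electrophilic divalent-rhodium carbenoid that adds across the ipso–ortho (C3a–C8) bond of the anisole ring to give norcaradiene 14, whose disrotatory 6π electrocyclic opening of the C3a–C8 bond delivers cycloheptatriene 15, so the benzene ring grows by one carbon (C8a) into the seven-membered ring. The closest known reaction type is the intramolecular Buchner reaction of 1-diazo-4-arylbutan-2-ones, which is established for α-methyl diazoketones and for fully substituted benzylic carbons. The five-membered ring is closed by attack of the carbenoid carbon C8a on the ipso carbon through a four-atom tether (5-exo-type closure onto the arene π bond), whereas the seven-membered ring is not closed but arises by cleavage of the former aromatic C3a–C8 bond. The new quaternary stereocentre C8a is controlled by C3: in the reacting conformer the benzylic substituent lying near the arene plane beside the ortho-methoxy group must be the small silyloxy group (allylic 1,3-strain) and the isopropyl group points away, which puts the 8a-methyl cis to the silyloxy group and trans to isopropyl. The step needs arene addition to win over 1,5 C–H insertion into the isopropyl methine and over hydride migration from the diazo-methyl group, which the electron-rich ring (ipso carbon ortho to OMe and para to Me), the oxygenated quaternary neighbour of the methine and the acetate ligands should secure. It also needs attack at the unsubstituted ortho carbon and not at the methoxy-bearing one, which sterics favour and which leaves the methoxy group as the C4 enol ether, the latent C4 ketone.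

Step 8
Reactants: 15 (3R,8aR)-4-methoxy-6,8a-dimethyl-3-(propan-2-yl)-3-[(triethylsilyl)oxy]-3,8a-dihydroazulen-1(2H)-one
Product: 16 (3R,3aR,8aR)-6,8a-dimethyl-3-(propan-2-yl)-3-[(triethylsilyl)oxy]-2,3,3a,8a-tetrahydroazulene-1,4-dione
Conditions: (CO2H)2, THF/H2O, 0 °C → rt
Reagents that add atoms: water, O
Why: Weak-acid (general acid-catalysed) enol ether hydrolysis: C-protonation at C3a, hydration of the C4 oxocarbenium ion and loss of methanol give the conjugated 5,7-dien-4-one, and the proton should enter on the β face, anti to the pseudo-axial 8a-methyl and the 3α-silyloxy group, which sets the trans ring fusion (H-3a β), while oxalic acid is too weak to ionise the tertiary silyl ether.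

Step 9
Reactants: 16 (3R,3aR,8aR)-6,8a-dimethyl-3-(propan-2-yl)-3-[(triethylsilyl)oxy]-2,3,3a,8a-tetrahydroazulene-1,4-dione
Product: 17 (1R,3R,3aR,8aR)-1-hydroxy-6,8a-dimethyl-3-(propan-2-yl)-3-[(triethylsilyl)oxy]-1,2,3,3a-tetrahydroazulen-4(8aH)-one
Conditions: NaBH4, MeOH/CH2Cl2 1:1, −78 °C
Reagents that add atoms: none
Why: Borohydride reduction at −78 °C discriminates the saturated cyclopentanone from the conjugated dienone (ketone over enone), and hydride should attack C1 from the β face, anti to the axial angular 8a-methyl as in 17-keto steroids, giving the 1α-alcohol cis to the methyl group.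

Step 10
Reactants: 17 (1R,3R,3aR,8aR)-1-hydroxy-6,8a-dimethyl-3-(propan-2-yl)-3-[(triethylsilyl)oxy]-1,2,3,3a-tetrahydroazulen-4(8aH)-one
Product: 18 (1R,3R,3aR,8aR)-6,8a-dimethyl-3-(propan-2-yl)-1,3-bis[(triethylsilyl)oxy]-1,2,3,3a-tetrahydroazulen-4(8aH)-one
Conditions: TESOTf, 2,6-lutidine, CH2Cl2, −78 °C
Reagents that add atoms: triethylsilyl trifluoromethanesulfonate, CC[Si](CC)(CC)OS(=O)(=O)C(F)(F)F
Why: Silyl triflate silylation of the neopentyl secondary alcohol, which keeps the C1 hydroxyl out of the later esterifications; no stereocentre is touched.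

Step 11
Reactants: 18 (1R,3R,3aR,8aR)-6,8a-dimethyl-3-(propan-2-yl)-1,3-bis[(triethylsilyl)oxy]-1,2,3,3a-tetrahydroazulen-4(8aH)-one
Product: 19 7β,8β-epoxide of 18 (7β,8β-epoxy-6,8aα-dimethyl-3β-(propan-2-yl)-1α,3α-bis[(triethylsilyl)oxy]-1,2,3,3a,7,8-hexahydroazulen-4(8aH)-one; H-3a β)
Conditions: m-CPBA, NaHCO3, CH2Cl2, 0 °C
Reagents that add atoms: 3-chloroperoxybenzoic acid, OOC(=O)c1cccc(Cl)c1
Why: Prilezhaev epoxidation takes the more electron-rich distal (γ,δ) C7=C8 bond of the dienone, and the peracid should approach anti to the axial 8a-methyl on the adjacent carbon, so the epoxide oxygen (the future C8–O) is β.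

Step 12
Reactants: 19 7β,8β-epoxide of 18
Product: 21 (1R,3R,3aS,4S,8R,8aS)-6,8a-dimethyl-3-(propan-2-yl)-1,3-bis[(triethylsilyl)oxy]-1,2,3,3a,4,5,8,8a-octahydroazulene-4,8-diol, via hydroxy enone 20 (not isolated)
Conditions: SmI2 (2.5 equiv), THF/MeOH, −78 °C; then SmI2 (4 equiv), H2O, Et3N, −78 → 0 °C
Reagents that add atoms: none
Why: Divalent samarium first opens the γ,δ-epoxy enone (ketyl formation, cleavage of the allylic C7–O bond, α-protonation of the samarium dienolate) to the 8β-hydroxy-6-en-4-one with C8 untouched, and then, activated by H2O/Et3N, reduces the C4 ketone through an α-oxy organosamarium that should be protonated to the more stable equatorial 4β-alcohol (an axial 4α-hydroxyl would be 1,3-diaxial to the 8a-methyl).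

Step 13
Reactants: 21 (1R,3R,3aS,4S,8R,8aS)-6,8a-dimethyl-3-(propan-2-yl)-1,3-bis[(triethylsilyl)oxy]-1,2,3,3a,4,5,8,8a-octahydroazulene-4,8-diol; 22 angelic acid
Product: 23 (1R,3R,3aS,4S,8R,8aS)-8-hydroxy-6,8a-dimethyl-3-(propan-2-yl)-1,3-bis[(triethylsilyl)oxy]-1,2,3,3a,4,5,8,8a-octahydroazulen-4-yl (2Z)-2-methylbut-2-enoate
Conditions: 22 (1.1 equiv), 2,4,6-Cl3C6H2COCl (1.1 equiv), Et3N, toluene, rt; then 21, 60 °C
Reagents that add atoms: none
Why: Yamaguchi-type acylation with one equivalent of the mixed anhydride of angelic acid, run without a nucleophilic catalyst so that the Z double bond does not isomerise to the tiglate, should take the equatorial 4β-OH (flanked by a CH2 and a CH) in preference to the neopentyl allylic 8β-OH; only an O–acyl bond forms, so no stereocentre is touched.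

Step 14
Reactants: 23 (1R,3R,3aS,4S,8R,8aS)-8-hydroxy-6,8a-dimethyl-3-(propan-2-yl)-1,3-bis[(triethylsilyl)oxy]-1,2,3,3a,4,5,8,8a-octahydroazulen-4-yl (2Z)-2-methylbut-2-enoate; 22 angelic acid
Product: 24 (1R,3R,3aS,4S,8R,8aS)-6,8a-dimethyl-3-(propan-2-yl)-1,3-bis[(triethylsilyl)oxy]-1,2,3,3a,4,5,8,8a-octahydroazulene-4,8-diyl bis[(2Z)-2-methylbut-2-enoate]
Conditions: 22 (4 equiv), 2,4,6-Cl3C6H2COCl (4 equiv), Et3N, toluene, rt; then 23, 100 °C
Reagents that add atoms: none
Why: The same mixed-anhydride (Yamaguchi-type) acylation, now with excess reagent and more heat and again without a nucleophilic catalyst to keep the Z geometry, should force the remaining hindered 8β-OH to the second angelate with no stereocentre touched; any 8-mono-angelate or bis-angelate carried over from step 13 converges on 24 here.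

Step 15
Reactants: 24 bis(triethylsilyl) ether of the target
Product: 26 (1R,3R,3aS,4S,8R,8aR)-1,3-dihydroxy-6,8a-dimethyl-3-(propan-2-yl)-1,2,3,3a,4,5,8,8a-octahydroazulene-4,8-diyl bis[(2Z)-2-methylbut-2-enoate], via 3-monosilyl ether 25 (not isolated)
Conditions: HF·pyridine, pyridine, THF, 0 °C → rt
Reagents that add atoms: none
Why: Buffered fluoride-mediated cleavage of both triethylsilyl ethers (the secondary one first) should leave the two angelate esters and their Z alkenes intact and gives the target.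

**Compound list**

1 | 1-bromo-2-methoxy-4-methylbenzene | COc1cc(C)ccc1Br | starting material
2 | ethyl 4-methylpent-2-ynoate | CCOC(=O)C#CC(C)C | starting material
3 | (2-methoxy-4-methylphenyl)lithium | [Li]c1ccc(C)cc1OC | intermediate
4 | lithium bis(2-methoxy-4-methylphenyl)cuprate | [Li+].COc1cc(C)ccc1[Cu-]c1ccc(C)cc1OC | intermediate
5 | lithium (2-methoxy-4-methylphenyl)[(Z)-1-ethoxy-3-(2-methoxy-4-methylphenyl)-4-methyl-1-oxopent-2-en-2-yl]cuprate | [Li+].CCOC(=O)/C([Cu-]c1ccc(C)cc1OC)=C(/c1ccc(C)cc1OC)C(C)C | intermediate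
6 | ethyl (E)-3-(2-methoxy-4-methylphenyl)-4-methylpent-2-enoate | CCOC(=O)/C=C(/c1ccc(C)cc1OC)C(C)C | intermediate
7 | ethyl (2S,3R)-3-(2-methoxy-4-methylphenyl)-3-(propan-2-yl)oxirane-2-carboxylate | CCOC(=O)[C@H]1O[C@]1(C(C)C)c2ccc(C)cc2OC | intermediate
8 | ethyl (3R)-3-hydroxy-3-(2-methoxy-4-methylphenyl)-4-methylpentanoate | CCOC(=O)C[C@@](O)(C(C)C)c1ccc(C)cc1OC | intermediate
9 | ethyl (3R)-3-(2-methoxy-4-methylphenyl)-4-methyl-3-[(triethylsilyl)oxy]pentanoate | CCOC(=O)C[C@@](O[Si](CC)(CC)CC)(C(C)C)c1ccc(C)cc1OC | intermediate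
10 | (3R)-N-methoxy-3-(2-methoxy-4-methylphenyl)-N,4-dimethyl-3-[(triethylsilyl)oxy]pentanamide | CON(C)C(=O)C[C@@](O[Si](CC)(CC)CC)(C(C)C)c1ccc(C)cc1OC | intermediate
11 | (5R)-5-(2-methoxy-4-methylphenyl)-6-methyl-5-[(triethylsilyl)oxy]heptan-3-one | CCC(=O)C[C@@](O[Si](CC)(CC)CC)(C(C)C)c1ccc(C)cc1OC | intermediate
12 | (6R)-1,1,1-trifluoro-6-(2-methoxy-4-methylphenyl)-3,7-dimethyl-6-[(triethylsilyl)oxy]octane-2,4-dione (carried on crude; C3 not defined) | CC(C(=O)C(F)(F)F)C(=O)C[C@@](O[Si](CC)(CC)CC)(C(C)C)c1ccc(C)cc1OC | intermediate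
13 | (5R)-2-diazo-5-(2-methoxy-4-methylphenyl)-6-methyl-5-[(triethylsilyl)oxy]heptan-3-one | CC(=[N+]=[N-])C(=O)C[C@@](O[Si](CC)(CC)CC)(C(C)C)c1ccc(C)cc1OC | intermediate
14 | norcaradiene valence isomer of 15 (cyclopropane C3a–C8–C8a; diene C4=C5 and C6=C7) | O=C1C[C@@](O[Si](CC)(CC)CC)(C(C)C)[C@@]23C(OC)=CC(C)=C[C@@H]2[C@@]13C | intermediate
15 | (3R,8aR)-4-methoxy-6,8a-dimethyl-3-(propan-2-yl)-3-[(triethylsilyl)oxy]-3,8a-dihydroazulen-1(2H)-one (8a-methyl cis to the 3-silyloxy group) | O=C1C[C@@](O[Si](CC)(CC)CC)(C(C)C)C2=C(OC)C=C(C)C=C[C@@]12C | intermediate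
16 | (3R,3aR,8aR)-6,8a-dimethyl-3-(propan-2-yl)-3-[(triethylsilyl)oxy]-2,3,3a,8a-tetrahydroazulene-1,4-dione (trans-fused; H-3a β) | O=C1C[C@@](O[Si](CC)(CC)CC)(C(C)C)[C@@H]2C(=O)C=C(C)C=C[C@@]12C | intermediate
17 | (1R,3R,3aR,8aR)-1-hydroxy-6,8a-dimethyl-3-(propan-2-yl)-3-[(triethylsilyl)oxy]-1,2,3,3a-tetrahydroazulen-4(8aH)-one (1α-OH) | O[C@@H]1C[C@@](O[Si](CC)(CC)CC)(C(C)C)[C@@H]2C(=O)C=C(C)C=C[C@@]12C | intermediate
18 | (1R,3R,3aR,8aR)-6,8a-dimethyl-3-(propan-2-yl)-1,3-bis[(triethylsilyl)oxy]-1,2,3,3a-tetrahydroazulen-4(8aH)-one | CC[Si](CC)(CC)O[C@@H]1C[C@@](O[Si](CC)(CC)CC)(C(C)C)[C@@H]2C(=O)C=C(C)C=C[C@@]12C | intermediate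
19 | 7β,8β-epoxy-6,8aα-dimethyl-3β-(propan-2-yl)-1α,3α-bis[(triethylsilyl)oxy]-1,2,3,3a,7,8-hexahydroazulen-4(8aH)-one (H-3a β) | CC[Si](CC)(CC)O[C@@H]1C[C@@](O[Si](CC)(CC)CC)(C(C)C)[C@@H]2C(=O)C=C(C)[C@H]3O[C@H]3[C@@]12C | intermediate
20 | 8β-hydroxy-6,8aα-dimethyl-3β-(propan-2-yl)-1α,3α-bis[(triethylsilyl)oxy]-1,2,3,3a,5,8-hexahydroazulen-4(8aH)-one (H-3a β) | CC[Si](CC)(CC)O[C@@H]1C[C@@](O[Si](CC)(CC)CC)(C(C)C)[C@@H]2C(=O)CC(C)=C[C@@H](O)[C@@]12C | intermediate
21 | (1R,3R,3aS,4S,8R,8aS)-6,8a-dimethyl-3-(propan-2-yl)-1,3-bis[(triethylsilyl)oxy]-1,2,3,3a,4,5,8,8a-octahydroazulene-4,8-diol (4β-OH, 8β-OH) | CC[Si](CC)(CC)O[C@@H]1C[C@@](O[Si](CC)(CC)CC)(C(C)C)[C@@H]2[C@@H](O)CC(C)=C[C@@H](O)[C@@]12C | intermediate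
22 | angelic acid, (2Z)-2-methylbut-2-enoic acid | C/C=C(/C)C(=O)O | starting material
23 | (1R,3R,3aS,4S,8R,8aS)-8-hydroxy-6,8a-dimethyl-3-(propan-2-yl)-1,3-bis[(triethylsilyl)oxy]-1,2,3,3a,4,5,8,8a-octahydroazulen-4-yl (2Z)-2-methylbut-2-enoate (4β-mono-angelate of 21; 8β-OH free) | CC[Si](CC)(CC)O[C@@H]1C[C@@](O[Si](CC)(CC)CC)(C(C)C)[C@@H]2[C@@H](OC(=O)/C(C)=C\C)CC(C)=C[C@@H](O)[C@@]12C | intermediate
24 | (1R,3R,3aS,4S,8R,8aS)-6,8a-dimethyl-3-(propan-2-yl)-1,3-bis[(triethylsilyl)oxy]-1,2,3,3a,4,5,8,8a-octahydroazulene-4,8-diyl bis[(2Z)-2-methylbut-2-enoate] | CC[Si](CC)(CC)O[C@@H]1C[C@@](O[Si](CC)(CC)CC)(C(C)C)[C@@H]2[C@@H](OC(=O)/C(C)=C\C)CC(C)=C[C@@H](OC(=O)/C(C)=C\C)[C@@]12C | intermediate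
25 | 3-O-triethylsilyl ether of the target (1α-OH free) | O[C@@H]1C[C@@](O[Si](CC)(CC)CC)(C(C)C)[C@@H]2[C@@H](OC(=O)/C(C)=C\C)CC(C)=C[C@@H](OC(=O)/C(C)=C\C)[C@@]12C | intermediate
26 | CNP0249167.2, (1R,3R,3aS,4S,8R,8aR)-1,3-dihydroxy-6,8a-dimethyl-3-(propan-2-yl)-1,2,3,3a,4,5,8,8a-octahydroazulene-4,8-diyl bis[(2Z)-2-methylbut-2-enoate] | C/C=C(/C)C(=O)O[C@H]1CC(C)=C[C@@H](OC(=O)/C(C)=C\C)[C@@]2(C)[C@H](O)C[C@@](O)(C(C)C)[C@H]12 | target

**Step count and risks**

Total steps: 15. Longest linear sequence: 15 steps (1 and 2 to 26).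

The ring expansion (step 7) rests on close analogy in both reaction type and sense of induction; the three steps judged most likely to fail are 2, 8 and 12.

Step 2. The dioxirane may transfer oxygen too slowly to the hindered, electron-poor trisubstituted alkene, so that catalyst decomposition outruns epoxidation, or with poor facial discrimination because the isopropyl group sits cis to the ester. The fallback sets out from 6 and comes back at 7, and replaces substrate-recognition by the dioxirane with reagent control through a bound allylic alcohol. Ester 6 is reduced (i-Bu2AlH, CH2Cl2, −78 °C) to (E)-3-(2-methoxy-4-methylphenyl)-4-methylpent-2-en-1-ol F1. Sharpless asymmetric epoxidation (Ti(Oi-Pr)4, D-(−)-diethyl tartrate, t-BuOOH, 4 Å sieves, CH2Cl2, −20 °C) should then give [(2R,3R)-3-(2-methoxy-4-methylphenyl)-3-(propan-2-yl)oxiran-2-yl]methanol F2. Oxidation of the primary alcohol (TEMPO, PhI(OAc)2, MeCN/H2O) gives (2S,3R)-3-(2-methoxy-4-methylphenyl)-3-(propan-2-yl)oxirane-2-carboxylic acid F3, and O-alkylation (EtI, K2CO3, DMF) returns 7.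

Step 8. Protonation of the trienol ether may occur on the α face and give the cis ring fusion, or the tertiary silyloxy group may be lost by ionisation or β-elimination. The fallback sets out from 15 and comes back at 16, and exchanges kinetic protonation for thermodynamic control. Hydrolysis is run as before without regard to the C3a ratio, and the cis-fused (3R,3aS,8aR)-6,8a-dimethyl-3-(propan-2-yl)-3-[(triethylsilyl)oxy]-2,3,3a,8a-tetrahydroazulene-1,4-dione F4 is equilibrated through its C4 dienolate (DBU cat., toluene, rt). The trans-fused 16 should be favoured, because cis fusion forces the C4 carbonyl arm cis to the isopropyl group on the neighbouring quaternary carbon, whereas in 16 it is cis to the smaller oxygen substituent; the poor silanolate leaving group should hold back elimination under catalytic amidine.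

Step 12. Protonation of the α-oxy organosamarium may occur from the less hindered side and give the axial 4α-alcohol, or the β,γ-enone may slip into conjugation before it is reduced. The fallback sets out from 19 and comes back at 23, and replaces thermodynamic reduction by kinetic reduction followed by inversion. The first SmI2 stage alone is run and 20 is isolated. Luche reduction (NaBH4, CeCl3·7H2O, MeOH, −78 °C) should add hydride from the open equatorial side, the axial path being blocked by the 8a-methyl, to give (1R,3R,3aS,4R,8R,8aS)-6,8a-dimethyl-3-(propan-2-yl)-1,3-bis[(triethylsilyl)oxy]-1,2,3,3a,4,5,8,8a-octahydroazulene-4,8-diol F5. Mitsunobu esterification with 22 (PPh3, DIAD, toluene, 0 °C → rt) then inverts C4 and gives mono-angelate 23 directly; the neopentyl allylic 8β-OH should resist displacement. The route is rejoined at 23, which enters step 14.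

**Further compounds**

F1 | step 2 | (E)-3-(2-methoxy-4-methylphenyl)-4-methylpent-2-en-1-ol | OC/C=C(/c1ccc(C)cc1OC)C(C)C
F2 | step 2 | [(2R,3R)-3-(2-methoxy-4-methylphenyl)-3-(propan-2-yl)oxiran-2-yl]methanol | OC[C@H]1O[C@]1(C(C)C)c2ccc(C)cc2OC
F3 | step 2 | (2S,3R)-3-(2-methoxy-4-methylphenyl)-3-(propan-2-yl)oxirane-2-carboxylic acid | OC(=O)[C@H]1O[C@]1(C(C)C)c2ccc(C)cc2OC
F4 | step 8 | (3R,3aS,8aR)-6,8a-dimethyl-3-(propan-2-yl)-3-[(triethylsilyl)oxy]-2,3,3a,8a-tetrahydroazulene-1,4-dione (cis-fused 3a-epimer of 16) | O=C1C[C@@](O[Si](CC)(CC)CC)(C(C)C)[C@H]2C(=O)C=C(C)C=C[C@@]12C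
F5 | step 12 | (1R,3R,3aS,4R,8R,8aS)-6,8a-dimethyl-3-(propan-2-yl)-1,3-bis[(triethylsilyl)oxy]-1,2,3,3a,4,5,8,8a-octahydroazulene-4,8-diol (4α-epimer of 21) | CC[Si](CC)(CC)O[C@@H]1C[C@@](O[Si](CC)(CC)CC)(C(C)C)[C@@H]2[C@H](O)CC(C)=C[C@@H](O)[C@@]12C
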